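The time limit of 3.0 min weighs little on this flask: both runs have reached their highest reading of isomer of the product A by 80.0 s, earlier than the limit. The charge weighs little too, since those highest readings, 22 % at 19 mM and 19 % at 42 mM, differ by 3 percentage points against a scatter of 2 points on each, so the two runs are pooled for the flask between them.

| flask | substrate | remark | time |
|---|---|---|---|
| south-west | 19 mM | run made earlier |  |
| north-west | 42 mM | run made earlier |  |
| flask | 28 mM |  | 3.0 min |

| run | time / s | isomer of the product A / % | target / % |
|---|---|---|---|
| south-west | 20.0 | 10 | 34 |
| south-west | 30.0 | 12 | 44 |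
| south-west | 40.0 | 16 | 49 |
| south-west | 60.0 | 21 | 65 |
| south-west | 80.0 | 22 | 67 |
| south-west | 120 | 18 | 71 |
| north-west | 20.0 | 12 | 31 |
| north-west | 30.0 | 18 | 44 |
| north-west | 40.0 | 17 | 52 |
| north-west | 60.0 | 18 | 60 |
| north-west | 80.0 | 19 | 67 |
| north-west | 120 | 19 | 73 |

(standard deviation of a reading: 2 percentage points)

- a reading or a percentage of target counts all its forms, free or not

- time, not beyond 3.0 min, at which the flask holds most isomer of the product A
- the amount of isomer of the product A, in percent of the substrate charged, at that time

In this reckoning the height follows the early share of isomer of the product A (the selectivity) in direct proportion, and the rest hangs on two rates, with [substrate] taken as what the readings leave over: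

k = 0.0251 s⁻¹

φ = 25.3 %

d = 0.00257 s⁻¹

Here d is the net drain coefficient, the fall of ln[isomer of the product A] per unit time once the consumption of substrate, read as faster than this drain, is taken as over. It is the weak number, because a drain of 0.00513 s⁻¹, larger than the one read, lies within the scatter of its four readings and would give 1.33 min and 16.8 %. Taken as read, it gives:

t = ln(k/d)/(k − d) = 1.68 min

height = φ·exp(−d·t) = 19.5 %

The forecast stands at 1.3 min and 20.5 %, earlier than this reckoning, and notes “The peak is flat”.

The flask gives 1.36 min and 20.4 %.

    substrate ⇌ target (K = 3.00, k = 0.0227 s⁻¹)
    substrate ⇌ isomer of the product A (K = 2.22, k = 0.00827 s⁻¹)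
    target ⇌ isomer of the product A (k = 5.92 × 10⁻⁴ s⁻¹)
    crystals ⇌ target, rate k4*(cs4 - [target]) while solid is left; crystals form when [target] > cs4 (solubility = 0.730 mM, k = 0.351 s⁻¹)
    target ⇌ isomer of the product B (K = 2.60, k = 0.00434 s⁻¹)

From 20.4 % at 1.36 min, d carries this flask to 15.8 % at 3.0 min, while the flask holds 16.7 %, with 10.9 % of substrate still present at its highest point. By 3.0 min substrate in this flask stands at 3.23 %, and the same flask read at 5.0 min, with substrate at 2.24 %, is the neighbour on which d is tried: d takes 16.7 % down to 12.3 %, and the neighbour flask holds 11.8 %.

All runs stem from a simulated flask from invented constants; noise was put on by code.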